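**Retrosynthetic overview**

1. The cyclohexene ring is formed first: an enantioselective Diels–Alder reaction of methacrolein with (E)-3-methylpenta-1,3-diene sets both stereocentres, and the aldehyde is methylenated to a vinylcyclohexene.
2. Hex-4-yn-1-ol and methyl vinyl ether give an (E)-iodoalkene head piece; hydroboration/B-alkyl Suzuki coupling with the vinylcyclohexene fixes the E trisubstituted alkene, and oxidation plus enol acetylation give an acyclic 3-acetoxy-2-methoxy-1,3-diene.
3. The quinone ring (C1=O, C2–OH, C3–side chain, C4=O, C5–OMe, C6–H) is formed last. It is cut at C6–C1 and at C2–C3, the C(OH)–C(side chain) bond, which is the ring-closing bond; methyl chlorooxoacetate supplies C1–C2 in a one-flask C-acylation/deacetylative Dieckmann closure.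
4. Enabling feature: the ring oxygens sit as two vicinal pairs. C1/C2 is an oxalyl unit and C4/C5 is the mono-methyl enol ether of an α-diketone, so C6 (enol-ether carbon) and C3 (α to the C4 ketone) are both nucleophiles. The hydroxyquinone is simply the enol of the Claisen product cyclohex-5-ene-1,2,4-trione, so no redox step is needed and the OH/OMe positions are fixed by the precursor.

Key step: step 9

Assumption: the (S)-proline-derived oxazaborolidinium catalyst is taken to expose the enal face that leads to (1S,2R)-3 (if the sense proves opposite, the (R)-catalyst is used); commercial 3-methylpenta-1,3-diene (E/Z mixture) is used in excess because only the E isomer can reach the s-cis geometry.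

**Route**

Step 1
Reactants: 1 methacrolein (2-methylprop-2-enal); 2 (E)-3-methylpenta-1,3-diene
Product: 3 (1S,2R)-1,2,3-trimethylcyclohex-3-ene-1-carbaldehyde (2-methyl cis to CHO)
Conditions: protonated (S)-3,3-diphenyl-1-(o-tolyl)pyrrolo-oxazaborolidine (from (S)-diphenylprolinol and o-tolylboroxine, activated with Tf2NH, 10 mol%), CH2Cl2, −78 °C
Reagents that add atoms: none
Why: Catalytic enantioselective Diels–Alder reaction in which the boron-bound s-trans enal reacts through the formyl-endo transition state with the unsubstituted diene terminus bonding to the enal CH2 ("ortho" control by the terminal methyl), so the new C2 methyl should end cis to CHO, while the catalyst aryl group blocks one enal face and thereby fixes the absolute configuration of the quaternary C1 and of C2.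

Step 2
Reactants: 3 (1S,2R)-1,2,3-trimethylcyclohex-3-ene-1-carbaldehyde
Product: 4 (5R,6R)-5-ethenyl-1,5,6-trimethylcyclohex-1-ene
Conditions: Ph3PCH3Br, KOtBu, THF, 0 → 23 °C
Reagents that add atoms: methyltriphenylphosphonium bromide, C[P+](c1ccccc1)(c1ccccc1)c1ccccc1.[Br-]
Why: Wittig methylenation of a non-enolisable α-quaternary aldehyde should proceed without risk to either stereocentre.

Step 3
Reactants: 5 hex-4-yn-1-ol
Product: 7 (4E)-5-iodohex-4-en-1-ol, via alkenylzirconocene chloride 6 (not isolated)
Conditions: Cp2Zr(H)Cl (3 equiv), THF, 50 °C; then I2, 0 °C; H2O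
Reagents that add atoms: iodine, II
Why: Hydrozirconation–iodination in which syn Zr–H addition with thermodynamic equilibration (excess reagent, warming) should place zirconium on the methyl-bearing alkyne carbon and iodinolysis with retention should give the E iodoalkene, the hydroxyl being carried as its zirconium alkoxide.

Step 4
Reactants: 7 (4E)-5-iodohex-4-en-1-ol
Product: 8 (4E)-5-iodohex-4-enal
Conditions: (nPr4N)RuO4 (5 mol%), NMO, 4 Å MS, CH2Cl2, 23 °C
Reagents that add atoms: none
Why: Ley–Griffith oxidation should take the primary alcohol to the aldehyde without touching the iodoalkene.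

Step 5
Reactants: 8 (4E)-5-iodohex-4-enal; 9 methyl vinyl ether
Product: 11 (6E)-7-iodo-2-methoxyocta-1,6-dien-3-ol (racemic), via 1-methoxyvinyllithium 10 (not isolated)
Conditions: 9, tBuLi, THF, −78 → 0 °C; then 8, −78 °C; H2O
Reagents that add atoms: none
Why: α-Lithiation of the vinyl ether and 1,2-addition of this acyl-anion equivalent to the aldehyde at −78 °C should outrun iodine–lithium exchange; the carbinol centre forms without control and is erased in step 7.

Step 6
Reactants: 4 (5R,6R)-5-ethenyl-1,5,6-trimethylcyclohex-1-ene; 11 (6E)-7-iodo-2-methoxyocta-1,6-dien-3-ol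
Product: 13 (6E)-2-methoxy-7-methyl-9-[(1R,2S)-1,2,3-trimethylcyclohex-3-en-1-yl]nona-1,6-dien-3-ol (both C3 epimers), via B-alkyl-9-BBN 12 (not isolated)
Conditions: 4 (1.3 equiv), 9-BBN-H (1.2 equiv), THF, 0 → 23 °C; then 3 M aq. NaOH, 11, PdCl2(dppf) (5 mol%), THF, 23 → 50 °C
Reagents that add atoms: none
Why: 9-BBN should hydroborate only the monosubstituted vinyl group (anti-Markovnikov), and the B-alkyl Suzuki–Miyaura coupling should join the primary alkylborane to the iodoalkene with retention of the E geometry, no stereocentre being touched.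

Step 7
Reactants: 13 (6E)-2-methoxy-7-methyl-9-[(1R,2S)-1,2,3-trimethylcyclohex-3-en-1-yl]nona-1,6-dien-3-ol
Product: 14 (6E)-2-methoxy-7-methyl-9-[(1R,2S)-1,2,3-trimethylcyclohex-3-en-1-yl]nona-1,6-dien-3-one
Conditions: (nPr4N)RuO4 (5 mol%), NMO, 4 Å MS, CH2Cl2, 23 °C
Reagents that add atoms: none
Why: Ley–Griffith oxidation of the allylic secondary alcohol should give the α-methoxy enone and converge both carbinol epimers, the base-free conditions sparing the enol ether.

Step 8
Reactants: 14 (6E)-2-methoxy-7-methyl-9-[(1R,2S)-1,2,3-trimethylcyclohex-3-en-1-yl]nona-1,6-dien-3-one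
Product: 16 (3Z,6E)-2-methoxy-7-methyl-9-[(1R,2S)-1,2,3-trimethylcyclohex-3-en-1-yl]nona-1,3,6-trien-3-yl acetate, via lithium dienolate 15 (not isolated)
Conditions: LiN(SiMe3)2, THF, −78 °C (14 added to the base); then Ac2O, −78 → 0 °C
Reagents that add atoms: acetic anhydride, CC(=O)OC(C)=O
Why: Kinetic deprotonation at the only enolisable position (C4) and O-acetylation of the lithium enolate should give the dienyl acetate, a latent enolate that is inert to acyl chlorides; the enol geometry (Z expected) is inconsequential.

Step 9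
Reactants: 16 (3Z,6E)-2-methoxy-7-methyl-9-[(1R,2S)-1,2,3-trimethylcyclohex-3-en-1-yl]nona-1,3,6-trien-3-yl acetate; 17 methyl chlorooxoacetate
Product: 20 metachromin C, via acetoxy trienoate 18 (not isolated), via diketo ester 19 (not isolated)
Conditions: 17 (1.2 equiv), pyridine, CH2Cl2, −20 → 0 °C; then NaOMe (4 equiv), MeOH, 0 → 23 °C; aq. HCl
Reagents that add atoms: none
Why: Pyridine-mediated C-acylation of the methoxy-substituted diene terminus (future C6) by 17 installs the oxalyl unit C1–C2 and gives 18; methoxide then cleaves the enol acetate, and the freed ketone enolate carbon (future C3) attacks the ester carbonyl (future C2), expelling methoxide to form the C2–C3 bond and the cyclohex-5-ene-1,2,4-trione, whose enol is 20 and whose irreversible deprotonation to the hydroxyquinone anion drives the sequence. The closest known reaction types are the C-acylation of 2-alkoxyalkenes by oxalyl chloride half esters and the Claisen/Dieckmann condensation of ketone enolates with oxalate ester carbonyls, as in the cyclisation of δ-keto esters to cyclohexane-1,3-diones. The six-membered ring closes in the 6-(enolendo)-exo-trig mode; no stereocentre is formed, and the two ring stereocentres and the E side-chain alkene are remote from all reacting sites. Site selectivity in the acylation should be secured because attack at the CH2 terminus gives a methoxy-stabilised oxocarbenium ion, whereas the enol acetate terminus is far less nucleophilic. In the closure, five-ring aldol addition to the C1 ketone and O-acylation are reversible under methoxide while the Claisen product is trapped as its anion, and methoxide matches both the ester and the enol ether so that any exchange is degenerate. The step is stereoconvergent in alkene geometry: the E/Z isomers of the C5=C6 enol ether interconvert by reversible methoxide addition–elimination and the enol acetate geometry is erased on enolate formation, so every isomer of 18 should funnel into 20.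

**Compound list**

1 | methacrolein (2-methylprop-2-enal) | CC(=C)C=O | starting material
2 | (E)-3-methylpenta-1,3-diene | C=C/C(C)=C/C | starting material
3 | (1S,2R)-1,2,3-trimethylcyclohex-3-ene-1-carbaldehyde (2-methyl cis to CHO) | O=C[C@@]1(C)CCC=C(C)[C@H]1C | intermediate
4 | (5R,6R)-5-ethenyl-1,5,6-trimethylcyclohex-1-ene (6-methyl cis to vinyl) | C=C[C@@]1(C)CCC=C(C)[C@H]1C | intermediate
5 | hex-4-yn-1-ol | CC#CCCCO | starting material
6 | (E)-alkenylzirconocene chloride of 5, zirconium on the methyl-bearing carbon, hydroxyl as zirconocene chloride alkoxide | C/C(=C\CCCO[Zr](Cl)(C1C=CC=C1)C1C=CC=C1)[Zr](Cl)(C1C=CC=C1)C1C=CC=C1 | intermediate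
7 | (4E)-5-iodohex-4-en-1-ol | C/C(I)=C\CCCO | intermediate
8 | (4E)-5-iodohex-4-enal | C/C(I)=C\CCC=O | intermediate
9 | methyl vinyl ether | COC=C | starting material
10 | 1-methoxyvinyllithium | [Li]C(=C)OC | intermediate
11 | (6E)-7-iodo-2-methoxyocta-1,6-dien-3-ol (racemic) | C=C(OC)C(O)CC/C=C(\C)I | intermediate
12 | 9-{2-[(1S,2S)-1,2,3-trimethylcyclohex-3-en-1-yl]ethyl}-9-borabicyclo[3.3.1]nonane (same spatial arrangement as 4; the descriptor change is formal) | B1(C2CCCC1CCC2)CC[C@@]1(C)CCC=C(C)[C@H]1C | intermediate
13 | (6E)-2-methoxy-7-methyl-9-[(1R,2S)-1,2,3-trimethylcyclohex-3-en-1-yl]nona-1,6-dien-3-ol (both C3 epimers) | C=C(OC)C(O)CC/C=C(\C)CC[C@@]1(C)CCC=C(C)[C@H]1C | intermediate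
14 | (6E)-2-methoxy-7-methyl-9-[(1R,2S)-1,2,3-trimethylcyclohex-3-en-1-yl]nona-1,6-dien-3-one | C=C(OC)C(=O)CC/C=C(\C)CC[C@@]1(C)CCC=C(C)[C@H]1C | intermediate
15 | lithium (3Z,6E)-2-methoxy-7-methyl-9-[(1R,2S)-1,2,3-trimethylcyclohex-3-en-1-yl]nona-1,3,6-trien-3-olate | C=C(OC)/C(O[Li])=C/C/C=C(\C)CC[C@@]1(C)CCC=C(C)[C@H]1C | intermediate
16 | (3Z,6E)-2-methoxy-7-methyl-9-[(1R,2S)-1,2,3-trimethylcyclohex-3-en-1-yl]nona-1,3,6-trien-3-yl acetate | C=C(OC)/C(OC(C)=O)=C/C/C=C(\C)CC[C@@]1(C)CCC=C(C)[C@H]1C | intermediate
17 | methyl chlorooxoacetate | COC(=O)C(Cl)=O | starting material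
18 | methyl (3E,5Z,8E)-5-acetoxy-4-methoxy-9-methyl-2-oxo-11-[(1R,2S)-1,2,3-trimethylcyclohex-3-en-1-yl]undeca-3,5,8-trienoate | COC(=O)C(=O)/C=C(OC)\C(OC(C)=O)=C\C/C=C(\C)CC[C@@]1(C)CCC=C(C)[C@H]1C | intermediate
19 | methyl (3E,8E)-4-methoxy-9-methyl-2,5-dioxo-11-[(1R,2S)-1,2,3-trimethylcyclohex-3-en-1-yl]undeca-3,8-dienoate | COC(=O)C(=O)/C=C(OC)\C(=O)CC/C=C(\C)CC[C@@]1(C)CCC=C(C)[C@H]1C | intermediate
20 | metachromin C, 2-hydroxy-5-methoxy-3-{(2E)-3-methyl-5-[(1R,2S)-1,2,3-trimethylcyclohex-3-en-1-yl]pent-2-en-1-yl}cyclohexa-2,5-diene-1,4-dione | COC1=CC(=O)C(O)=C(C/C=C(\C)CC[C@@]2(C)CCC=C(C)[C@H]2C)C1=O | target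

**Step count and risks**

Total step count: 9. Longest linear sequence: 7 steps (steps 3 to 9, from hex-4-yn-1-ol); the cyclohexene branch contributes steps 1 and 2.

The three steps most likely to fail:

Step 9. The process at risk is sluggish or unclean C-acylation of the cross-conjugated acetoxy diene (the enol acetate lowers the nucleophilicity of the enol ether, or the acetyl group is lost early), so that 19 is not generated cleanly in the flask. The fallback builds 19 stepwise at the alcohol oxidation level and isolates it. It sets out from 13: silylation (TBSCl, imidazole, DMF) should give the tert-butyldimethylsilyl ether F1, whose isolated enol ether is acylated with 17 and pyridine to the silyloxy keto ester F2. HF·pyridine should then give the hydroxy keto ester F3, and oxidation with (nPr4N)RuO4/NMO returns to the route at 19, which is closed to 20 with NaOMe in MeOH as in the second stage of step 9.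

Step 1. The process at risk is loss of facial control by the chiral Lewis acid with this 1,2-disubstituted diene (low enantiomeric purity), possibly together with erosion of endo and "ortho" selectivity at the temperature the catalyst needs. The fallback gives up asymmetric catalysis for resolution. It sets out from 1 and 2: cycloaddition with EtAlCl2 in CH2Cl2 at −78 °C should give the racemic aldehyde F4. Condensation with (1R,2R)-N,N'-dimethyl-1,2-diphenylethane-1,2-diamine should give the imidazolidine F5 and the diastereomeric imidazolidine F6 (from the enantiomer of 3), which are separated by chromatography. Mild aqueous acid hydrolysis of F5 returns to the route at 3; the quaternary α-carbon excludes epimerisation.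

Step 8. The process at risk is Michael self-condensation between the lithium enolate and unreacted enone during deprotonation, or C-acetylation on trapping. The fallback avoids exposing the enone to a strong base. It sets out from 14: soft enolisation with Me3SiOTf and Et3N in CH2Cl2 at 0 °C should give the trimethylsilyl dienol ether F7. MeLi in THF at 0 °C then releases the amine-free enolate 15, and Ac2O returns to the route at 16.

Further compounds
F1 | step 9 | tert-butyl{[(6E)-2-methoxy-7-methyl-9-[(1R,2S)-1,2,3-trimethylcyclohex-3-en-1-yl]nona-1,6-dien-3-yl]oxy}dimethylsilane (both C3 epimers) | C=C(OC)C(O[Si](C)(C)C(C)(C)C)CC/C=C(\C)CC[C@@]1(C)CCC=C(C)[C@H]1C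
F2 | step 9 | methyl (3E,8E)-5-[(tert-butyldimethylsilyl)oxy]-4-methoxy-9-methyl-2-oxo-11-[(1R,2S)-1,2,3-trimethylcyclohex-3-en-1-yl]undeca-3,8-dienoate (both C5 epimers) | COC(=O)C(=O)/C=C(OC)\C(O[Si](C)(C)C(C)(C)C)CC/C=C(\C)CC[C@@]1(C)CCC=C(C)[C@H]1C
F3 | step 9 | methyl (3E,8E)-5-hydroxy-4-methoxy-9-methyl-2-oxo-11-[(1R,2S)-1,2,3-trimethylcyclohex-3-en-1-yl]undeca-3,8-dienoate (both C5 epimers) | COC(=O)C(=O)/C=C(OC)\C(O)CC/C=C(\C)CC[C@@]1(C)CCC=C(C)[C@H]1C
F4 | step 1 | racemic (1S*,2R*)-1,2,3-trimethylcyclohex-3-ene-1-carbaldehyde | O=C[C@@]1(C)CCC=C(C)[C@H]1C.O=C[C@]1(C)CCC=C(C)[C@@H]1C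
F5 | step 1 | (4R,5R)-1,3-dimethyl-4,5-diphenyl-2-[(1S,2R)-1,2,3-trimethylcyclohex-3-en-1-yl]imidazolidine | CN1[C@H](c2ccccc2)[C@H](N(C)C1[C@@]1(C)CCC=C(C)[C@H]1C)c1ccccc1
F6 | step 1 | (4R,5R)-1,3-dimethyl-4,5-diphenyl-2-[(1R,2S)-1,2,3-trimethylcyclohex-3-en-1-yl]imidazolidine | CN1[C@H](c2ccccc2)[C@H](N(C)C1[C@]1(C)CCC=C(C)[C@@H]1C)c1ccccc1
F7 | step 8 | trimethyl{[(3Z,6E)-2-methoxy-7-methyl-9-[(1R,2S)-1,2,3-trimethylcyclohex-3-en-1-yl]nona-1,3,6-trien-3-yl]oxy}silane | C=C(OC)/C(O[Si](C)(C)C)=C/C/C=C(\C)CC[C@@]1(C)CCC=C(C)[C@H]1C
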